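**Assumption:** Gustastatin has no stereocentres and no stereogenic double bonds. It is achiral, so the "single enantiomer" requirement has nothing to control.

## Retrosynthetic overview
1. Gustastatin comes from the bis-dioxolane depside 15 by one global deketalisation.
2. Key step: ring A is not brought in as a hindered benzoic acid. It is built on the ester by Diels–Alder/aromatisation of aryl alkynoate 12 with Brassard's diene, which sets 2-OH/4-OMe directly.
3. Aryl alkynoate 12 comes from ring-B phenol 11 and ynoic acid 5, so the depside C–O bond forms at an unhindered sp-acid. Ring B arises by the same logic from methyl ynoate 4 and 1,1-dimethoxy-3-silyloxybutadiene, which sets 2-OMe/4-OH.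
4. Ynoates 4 and 5 both derive from one alkyne, 3, made from ethyl 3-oxooctanoate.
5. Ring order: B first, then A on B's phenolic oxygen. No phenol protecting groups or O-methylation steps are needed.

## Route

**Step 1**
Reactants: 1, ethyl 3-oxooctanoate
Product: 2, ethyl 2-(2-pentyl-1,3-dioxolan-2-yl)acetate
Conditions: ethylene glycol (2 equiv), p-TsOH·H2O (cat.), PhMe, reflux, Dean–Stark
Reagents that add atoms: ethylene glycol, OCCO
Why: Acid-catalysed ketalisation with azeotropic water removal takes only the ketone, and the ester is untouched.

**Step 2**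
Reactants: 2
Product: 3, 2-pentyl-2-(prop-2-yn-1-yl)-1,3-dioxolane
Conditions: DIBAL-H (1.05 equiv), CH2Cl2, −78 °C; then MeOH, K2CO3, Ohira–Bestmann reagent, −78 °C → rt; Rochelle salt work-up
Reagents that add atoms: dimethyl (1-diazo-2-oxopropyl)phosphonate, CC(=O)C(=[N+]=[N-])P(=O)(OC)OC (supplies the terminal alkyne carbon)
Why: One-pot partial ester reduction and Seyferth–Gilbert homologation (Ohira–Bestmann variant) converts the β-ketal aldehyde as it is released, so it never has to be isolated.

**Step 3**
Reactants: 3
Product: 4, methyl 4-(2-pentyl-1,3-dioxolan-2-yl)but-2-ynoate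
Conditions: n-BuLi, THF, −78 °C; ClCO2Me, −78 → 0 °C
Reagents that add atoms: methyl chloroformate, COC(=O)Cl
Why: This is C-acylation of a lithium acetylide with a chloroformate, and the ketal is inert to base.

**Step 4**
Reactants: 3
Product: 5, 4-(2-pentyl-1,3-dioxolan-2-yl)but-2-ynoic acid
Conditions: n-BuLi, THF, −78 °C; dry CO2, → 0 °C; cold 10% citric acid to pH ~3, rapid EtOAc extraction
Reagents that add atoms: carbon dioxide, O=C=O
Why: This is carboxylation of the lithium acetylide, and the cold, brief, weakly acidic work-up preserves the dioxolane.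

**Step 5**
Reactants: 6, acetyl chloride; 7, 1,1-dichloroethene
Product: 8, 4,4-dichlorobut-3-en-2-one
Conditions: AlCl3, CH2Cl2, 0 °C → rt; ice/HCl; distil over Na2CO3 (−HCl)
Reagents that add atoms: none besides reactants 6 and 7
Why: Aliphatic Friedel–Crafts (Kondakov-type) acylation of the alkene gives the trichloroketone, which loses HCl to form the conjugated dichlorovinyl ketone.

**Step 6**
Reactants: 8
Product: 9, 4,4-dimethoxybut-3-en-2-one
Conditions: NaOMe (2.2 equiv), MeOH, 0 °C → rt, anhydrous
Reagents that add atoms: sodium methoxide, [Na+].[O-]C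
Why: Two successive vinylic addition–elimination (SNV) steps at the β-carbon of the enone replace both chlorides with methoxy.

**Step 7**
Reactants: 9
Product: 10, 1,1-dimethoxy-3-(trimethylsilyloxy)buta-1,3-diene
Conditions: TMSCl, Et3N, ZnCl2 (cat.), PhH, 40 °C; filter, distil
Reagents that add atoms: chlorotrimethylsilane, C[Si](C)(C)Cl
Why: This is Danishefsky–Kitahara-type silyl enol ether formation, and the CH3 group is the only enolisable position.

**Step 8**
Reactants: 4; 10 (3 equiv)
Product: 11, methyl 4-hydroxy-2-methoxy-6-[(2-pentyl-1,3-dioxolan-2-yl)methyl]benzoate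
Conditions: o-xylene (2 M), 140 °C, sealed tube, 24 h; then KF, MeOH, rt
Reagents that add atoms: none besides reactant 10 (supplies C2–C5 of ring B, the 2-OMe and the 4-O)
Why: In this Diels–Alder/aromatisation of an alkynoate with a vinylketene acetal, the nucleophilic CH2 terminus of 10 bonds to the β-carbon of the ynoate. Loss of MeOH and desilylation then give only the 2-OMe/4-OH/6-alkyl pattern.

**Step 9**
Reactants: 11; 5
Product: 12, 3-methoxy-4-(methoxycarbonyl)-5-[(2-pentyl-1,3-dioxolan-2-yl)methyl]phenyl 4-(2-pentyl-1,3-dioxolan-2-yl)but-2-ynoate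
Conditions: DCC (1.2 equiv), DMAP (0.1 equiv), CH2Cl2, 0 °C → rt
Reagents that add atoms: none
Why: Steglich esterification joins an unhindered alkynoic acid to the single free, unhindered phenol. Low temperature and catalytic DMAP suppress ynoate-to-allenoate isomerisation.

**Step 10**
Reactants: 13, methyl (E)-3-methoxybut-2-enoate
Product: 14, 1,3-dimethoxy-1-(trimethylsilyloxy)buta-1,3-diene (Brassard's diene; ketene acetal geometry is lost later and does not matter)
Conditions: LDA, THF, −78 °C; TMSCl, −78 °C → rt; pentane filtration, Kugelrohr distillation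
Reagents that add atoms: chlorotrimethylsilane, C[Si](C)(C)Cl
Why: γ-Deprotonation of the vinylogous carbonate followed by O-silylation of the dienolate is the standard preparation of this diene.

**Step 11 (key step)**
Reactants: 12; 14 (4 equiv)
Product: 15, 3-methoxy-4-(methoxycarbonyl)-5-[(2-pentyl-1,3-dioxolan-2-yl)methyl]phenyl 2-hydroxy-4-methoxy-6-[(2-pentyl-1,3-dioxolan-2-yl)methyl]benzoate
Conditions: PhMe (2 M), 125 °C, sealed base-free tube, 24–36 h; concentrate; THF/AcOH/H2O (8:1:1), rt, 1 h
Reagents that add atoms: none besides reactant 14 (supplies C2–C5 of ring A, the 2-O and the 4-OMe)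
Why: Proposed new method: a depside is assembled by benzannulation on an aryl alkynoate. The closest known reaction type is the thermal Diels–Alder/aromatisation of alkyl alkynoates and macrocyclic ynolides with Brassard- or Danishefsky-type dienes. The aryloxy group lowers the ynoate LUMO relative to the methyl ester used in step 8. The diene CH2 terminus attacks the β-carbon, and the C(OMe)(OTMS) centre ends up next to the ester. Mild acid ionises the more basic OMe or hydrolyses the silyl ketal to the dienone, and both pathways give the chelated 2-OH with the 4-OMe retained. Neutral conditions leave the aryl ester, methyl ester and ketals intact, and any partly deketalised material converges in step 12.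

**Step 12**
Reactants: 15
Product: 16, gustastatin
Conditions: p-TsOH·H2O (0.2 equiv), acetone/H2O (10:1), rt → 35 °C; NaHCO3 quench at full conversion
Reagents that add atoms: water, O (supplies both ketone oxygens)
Why: Acid-catalysed hydrolysis/transketalisation of both dioxolanes proceeds under mild aqueous acid that aryl and methyl benzoates tolerate. Base is avoided because it would trigger enolate attack on the aryl ester and isocoumarin formation.

## Compound list
1 | ethyl 3-oxooctanoate | CCCCCC(=O)CC(=O)OCC | starting material
2 | ethyl 2-(2-pentyl-1,3-dioxolan-2-yl)acetate | CCCCCC1(CC(=O)OCC)OCCO1 | intermediate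
3 | 2-pentyl-2-(prop-2-yn-1-yl)-1,3-dioxolane | CCCCCC1(CC#C)OCCO1 | intermediate
4 | methyl 4-(2-pentyl-1,3-dioxolan-2-yl)but-2-ynoate | CCCCCC1(CC#CC(=O)OC)OCCO1 | intermediate
5 | 4-(2-pentyl-1,3-dioxolan-2-yl)but-2-ynoic acid | CCCCCC1(CC#CC(=O)O)OCCO1 | intermediate
6 | acetyl chloride | CC(=O)Cl | starting material
7 | 1,1-dichloroethene | C=C(Cl)Cl | starting material
8 | 4,4-dichlorobut-3-en-2-one | CC(=O)C=C(Cl)Cl | intermediate
9 | 4,4-dimethoxybut-3-en-2-one | CC(=O)C=C(OC)OC | intermediate
10 | 1,1-dimethoxy-3-(trimethylsilyloxy)buta-1,3-diene | C=C(O[Si](C)(C)C)C=C(OC)OC | intermediate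
11 | methyl 4-hydroxy-2-methoxy-6-[(2-pentyl-1,3-dioxolan-2-yl)methyl]benzoate | CCCCCC1(Cc2cc(O)cc(OC)c2C(=O)OC)OCCO1 | intermediate
12 | 3-methoxy-4-(methoxycarbonyl)-5-[(2-pentyl-1,3-dioxolan-2-yl)methyl]phenyl 4-(2-pentyl-1,3-dioxolan-2-yl)but-2-ynoate | CCCCCC1(CC#CC(=O)Oc2cc(CC3(CCCCC)OCCO3)c(C(=O)OC)c(OC)c2)OCCO1 | intermediate
13 | methyl (E)-3-methoxybut-2-enoate | CO/C(C)=C/C(=O)OC | starting material
14 | 1,3-dimethoxy-1-(trimethylsilyloxy)buta-1,3-diene (Brassard's diene) | C=C(OC)C=C(OC)O[Si](C)(C)C | intermediate
15 | bis(ethylene ketal) of gustastatin | CCCCCC1(Cc2cc(OC)cc(O)c2C(=O)Oc2cc(CC3(CCCCC)OCCO3)c(C(=O)OC)c(OC)c2)OCCO1 | intermediate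
16 | gustastatin (achiral) | CCCCCC(=O)Cc1cc(OC)cc(O)c1C(=O)Oc1cc(CC(=O)CCCCC)c(C(=O)OC)c(OC)c1 | target

## Summary
**Total steps:** 12
**Longest linear sequence:** 7 (steps 1, 2, 3, 8, 9, 11, 12). The diene branch, steps 5, 6, 7, 8, 9, 11, 12, is equally long.

**Three steps most likely to fail:**
1. **Step 11.**
   - Risks: the cycloaddition to the neopentyl-type β-substituted aryl ynoate may be slow, the diene may decompose, and competing loss of silanol would give the 2-OMe product.
   - Fallback: give up building ring A on the ester. Make the benzyl ynoate from 3 and ClCO2Bn, benzannulate it with 14, hydrogenolyse to the ring-A salicylic acid, and join it to phenol 11 by TFAA mixed-anhydride depside coupling.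
2. **Step 8.**
   - Risk: the less activated methyl ynoate may give a low yield at 140 °C.
   - Fallback: take ring B from the aromatic pool. Laterally lithiate methyl 4-(benzyloxy)-2-methoxy-6-methylbenzoate with LDA and acylate with N-methoxy-N-methylhexanamide. Ketalisation and hydrogenolysis then give 11.
3. **Step 12.**
   - Risk: the ortho aryl ester may capture the oxocarbenium ion, which would expel phenol B and form an isocoumarin, cleaving the depside.
   - Fallback: change the ketone mask to a 1,1-disubstituted alkene (2-methyleneheptyl arms), using ynoates made by Cu-catalysed coupling of propiolates with 2-(bromomethyl)hept-1-ene. Both ketones are then revealed at the end by neutral ozonolysis with Me2S, which involves no cationic intermediate.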